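Retrosynthesis: the guaiacyl silyl ether is removed first, then the oxane is opened at O1–C6, then the two ArCH2–CH2 bonds of the resulting 1,7-diarylheptane-3,5-diol are cut back to a five-carbon bis-epoxide.
Enabling feature: in the oxane (O1, C2 arylethyl, C4 hydroxyl, C6 syringyl) C6 is benzylic and para to the free phenol of the syringyl ring, so O1–C6 is the adduct of the C2 oxygen with a para-quinone methide; without that bond a nearly C2-symmetric anti-1,3-diol remains.
Forward: (2R,4R)-1,2:4,5-diepoxypentane is opened at one terminus by the benzylic Grignard reagent from silylated vanillin and at the other by the one from benzylated syringaldehyde; hydrogenolysis frees the syringyl phenol, Ag2O oxidation closes the only ring, and fluoride unmasks the guaiacyl phenol.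
Stereochemistry: C2 and C4 of the oxane are the two carbinol centres of the diepoxide, carried through untouched; C6 is set in the ring closure by the all-equatorial chair, which is also the thermodynamic isomer.

Key step: step 10

Assumption: (2R,4R)-1,2:4,5-diepoxypentane is taken as a purchasable chiral building block of high enantiomeric purity.

Step 1
Reactants: 1 vanillin (4-hydroxy-3-methoxybenzaldehyde)
Product: 2 3-methoxy-4-[(triisopropylsilyl)oxy]benzaldehyde
Conditions: TIPSCl, imidazole, DMF, rt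
Reagents that add atoms: chlorotriisopropylsilane (TIPSCl), CC(C)[Si](Cl)(C(C)C)C(C)C
Why: Imidazole-mediated O-silylation of the phenol (silyl ether protection) gives an aryl triisopropylsilyl ether that should survive the Grignard, hydrogenolysis and Ag2O steps and leave only at the end with fluoride.

Step 2
Reactants: 2 3-methoxy-4-[(triisopropylsilyl)oxy]benzaldehyde
Product: 3 {3-methoxy-4-[(triisopropylsilyl)oxy]phenyl}methanol
Conditions: NaBH4, MeOH/THF, 0 °C
Reagents that add atoms: none
Why: Hydride reduction of the aryl aldehyde with NaBH4 is chemoselective for the carbonyl group and should leave the hindered aryl silyl ether untouched at 0 °C.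

Step 3
Reactants: 3 {3-methoxy-4-[(triisopropylsilyl)oxy]phenyl}methanol
Product: 4 [4-(chloromethyl)-2-methoxyphenoxy]triisopropylsilane
Conditions: SOCl2, pyridine, CH2Cl2, 0 °C; used crude
Reagents that add atoms: thionyl chloride, O=S(Cl)Cl
Why: Deoxychlorination of the electron-rich benzylic alcohol with SOCl2 is fast at 0 °C, and pyridine traps the HCl so that the silyl ether is not exposed to acid.

Step 4
Reactants: 4 [4-(chloromethyl)-2-methoxyphenoxy]triisopropylsilane; 5 (2R,4R)-1,2:4,5-diepoxypentane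
Product: 7 (2S)-4-{3-methoxy-4-[(triisopropylsilyl)oxy]phenyl}-1-[(2R)-oxiran-2-yl]butan-2-ol, via guaiacyl benzylmagnesium chloride 6 (not isolated)
Conditions: Mg turnings, THF, 0 °C (slow addition of 4); then 5 (1.5 equiv), CuI (10 mol%), THF, −40 to −20 °C; aq NH4Cl
Reagents that add atoms: none
Why: Magnesium insertion gives the benzylic Grignard reagent, which under CuI catalysis opens one epoxide of the C2-symmetric bis-epoxide by SN2 attack at its unsubstituted terminus, so both C–O stereocentres are carried over unchanged and the excess of 5 holds back a second opening.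

Step 5
Reactants: 8 syringaldehyde (4-hydroxy-3,5-dimethoxybenzaldehyde)
Product: 9 4-(benzyloxy)-3,5-dimethoxybenzaldehyde
Conditions: BnBr, K2CO3, DMF, 60 °C
Reagents that add atoms: benzyl bromide, BrCc1ccccc1
Why: Williamson ether synthesis on the hindered but acidic syringyl phenol installs a benzyl ether that tolerates the organomagnesium steps and can be removed by hydrogenolysis before any sensitive benzylic C–O bond exists.

Step 6
Reactants: 9 4-(benzyloxy)-3,5-dimethoxybenzaldehyde
Product: 10 [4-(benzyloxy)-3,5-dimethoxyphenyl]methanol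
Conditions: NaBH4, MeOH/THF, 0 °C
Reagents that add atoms: none
Why: NaBH4 reduction of the aryl aldehyde to the benzylic alcohol is selective and does not affect the benzyl or methyl ethers.

Step 7
Reactants: 10 [4-(benzyloxy)-3,5-dimethoxyphenyl]methanol
Product: 11 2-(benzyloxy)-5-(chloromethyl)-1,3-dimethoxybenzene
Conditions: SOCl2, pyridine, CH2Cl2, 0 °C; used crude
Reagents that add atoms: thionyl chloride, O=S(Cl)Cl
Why: Deoxychlorination of the benzylic alcohol with SOCl2 and pyridine is a standard conversion that leaves aryl ethers intact.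

Step 8
Reactants: 11 2-(benzyloxy)-5-(chloromethyl)-1,3-dimethoxybenzene; 7 (2S)-4-{3-methoxy-4-[(triisopropylsilyl)oxy]phenyl}-1-[(2R)-oxiran-2-yl]butan-2-ol
Product: 13 (3S,5S)-1-[4-(benzyloxy)-3,5-dimethoxyphenyl]-7-{3-methoxy-4-[(triisopropylsilyl)oxy]phenyl}heptane-3,5-diol, via syringyl benzylmagnesium chloride 12 (not isolated)
Conditions: Mg turnings, THF, 0 °C (slow addition of 11); then 7 (12 in 3 equiv), CuI (15 mol%), THF, −40 to 0 °C; aq NH4Cl
Reagents that add atoms: none
Why: A second CuI-catalysed SN2 epoxide opening at the terminal carbon, with the first equivalent of 12 consumed by the free hydroxyl, joins the syringyl arm without touching either carbinol centre, so the anti (3S,5S) diol follows directly from the configuration of 5.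

Step 9
Reactants: 13 (3S,5S)-1-[4-(benzyloxy)-3,5-dimethoxyphenyl]-7-{3-methoxy-4-[(triisopropylsilyl)oxy]phenyl}heptane-3,5-diol
Product: 14 (3S,5S)-1-(4-hydroxy-3,5-dimethoxyphenyl)-7-{3-methoxy-4-[(triisopropylsilyl)oxy]phenyl}heptane-3,5-diol
Conditions: H2 (1 atm), Pd/C (10% Pd on carbon), EtOAc, rt
Reagents that add atoms: none
Why: Catalytic hydrogenolysis cleaves only the aryl benzyl ether, leaving the silyl ether and both alcohols, and is placed here so that the later para-hydroxybenzylic C–O bond of the oxane is never exposed to H2 over Pd.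

Step 10
Reactants: 14 (3S,5S)-1-(4-hydroxy-3,5-dimethoxyphenyl)-7-{3-methoxy-4-[(triisopropylsilyl)oxy]phenyl}heptane-3,5-diol
Product: 16 (2S,4R,6S)-2-(2-{3-methoxy-4-[(triisopropylsilyl)oxy]phenyl}ethyl)-6-(4-hydroxy-3,5-dimethoxyphenyl)oxan-4-ol, via para-quinone methide 15 (not isolated)
Conditions: Ag2O (3 equiv), CH2Cl2, rt, dark; filter through Celite; then CSA (5 mol%), CH2Cl2, 0 °C
Reagents that add atoms: none
Why: Ag2O takes two electrons and two protons from the only free phenol, a 4-alkyl-2,6-dimethoxyphenol, to give the planar para-quinone methide 15, whose exocyclic carbon is attacked by the hydroxyl on the future C2 in an intramolecular 1,6-oxa-addition that restores the aromatic ring and forms O1–C6, the trace of acid accelerating this addition. The closest known reaction type is the Ag2O or DDQ oxidation of 4-alkyl-2,6-dimethoxyphenols to para-quinone methides followed by intramolecular capture by a hydroxyl group. The oxane closes in a 6-exo-trig mode, whereas attack by the other hydroxyl would be a 4-exo closure to an oxetane and should not compete. The new stereocentre C6 is controlled by the existing C2 and C4 centres through a chair transition state with the arylethyl, hydroxyl and aryl groups all equatorial, and because the para-hydroxybenzylic ether can re-ionise under the acid, any trans isomer should equilibrate to this all-cis (6S) product. The step needs site selectivity between the two benzylic carbons, which is secured by the silyl ether on the guaiacyl ring (no free phenol there, hence no quinone methide), and chemoselectivity over the secondary alcohols, which Ag2O does not oxidise under these conditions.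

Step 11
Reactants: 16 (2S,4R,6S)-2-(2-{3-methoxy-4-[(triisopropylsilyl)oxy]phenyl}ethyl)-6-(4-hydroxy-3,5-dimethoxyphenyl)oxan-4-ol
Product: 17 (2S,4R,6S)-2-[2-(4-hydroxy-3-methoxyphenyl)ethyl]-6-(4-hydroxy-3,5-dimethoxyphenyl)oxan-4-ol (CNP0302691.1)
Conditions: TBAF, AcOH, THF, 0 °C
Reagents that add atoms: none
Why: Fluoride-induced desilylation of the aryl silyl ether is fast at 0 °C, and the AcOH buffer keeps the syringyl phenol protonated so that the para-hydroxybenzylic ether is not opened through its phenoxide, while any reversible opening would reclose to the same all-equatorial ring.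

Compound list
1 | vanillin (4-hydroxy-3-methoxybenzaldehyde) | COc1cc(C=O)ccc1O | starting material
2 | 3-methoxy-4-[(triisopropylsilyl)oxy]benzaldehyde | COc1cc(C=O)ccc1O[Si](C(C)C)(C(C)C)C(C)C | intermediate
3 | {3-methoxy-4-[(triisopropylsilyl)oxy]phenyl}methanol | COc1cc(CO)ccc1O[Si](C(C)C)(C(C)C)C(C)C | intermediate
4 | [4-(chloromethyl)-2-methoxyphenoxy]triisopropylsilane | COc1cc(CCl)ccc1O[Si](C(C)C)(C(C)C)C(C)C | intermediate
5 | (2R,4R)-1,2:4,5-diepoxypentane [(2R,2'R)-2,2'-methylenebis(oxirane)] | C1O[C@@H]1C[C@@H]1CO1 | starting material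
6 | {3-methoxy-4-[(triisopropylsilyl)oxy]benzyl}magnesium chloride (formed in the flask) | COc1cc(C[Mg]Cl)ccc1O[Si](C(C)C)(C(C)C)C(C)C | intermediate
7 | (2S)-4-{3-methoxy-4-[(triisopropylsilyl)oxy]phenyl}-1-[(2R)-oxiran-2-yl]butan-2-ol | COc1cc(CC[C@H](O)C[C@@H]2CO2)ccc1O[Si](C(C)C)(C(C)C)C(C)C | intermediate
8 | syringaldehyde (4-hydroxy-3,5-dimethoxybenzaldehyde) | COc1cc(C=O)cc(OC)c1O | starting material
9 | 4-(benzyloxy)-3,5-dimethoxybenzaldehyde | COc1cc(C=O)cc(OC)c1OCc1ccccc1 | intermediate
10 | [4-(benzyloxy)-3,5-dimethoxyphenyl]methanol | COc1cc(CO)cc(OC)c1OCc1ccccc1 | intermediate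
11 | 2-(benzyloxy)-5-(chloromethyl)-1,3-dimethoxybenzene | COc1cc(CCl)cc(OC)c1OCc1ccccc1 | intermediate
12 | [4-(benzyloxy)-3,5-dimethoxybenzyl]magnesium chloride (formed in the flask) | COc1cc(C[Mg]Cl)cc(OC)c1OCc1ccccc1 | intermediate
13 | (3S,5S)-1-[4-(benzyloxy)-3,5-dimethoxyphenyl]-7-{3-methoxy-4-[(triisopropylsilyl)oxy]phenyl}heptane-3,5-diol | COc1cc(CC[C@H](O)C[C@@H](O)CCc2cc(OC)c(OCc3ccccc3)c(OC)c2)ccc1O[Si](C(C)C)(C(C)C)C(C)C | intermediate
14 | (3S,5S)-1-(4-hydroxy-3,5-dimethoxyphenyl)-7-{3-methoxy-4-[(triisopropylsilyl)oxy]phenyl}heptane-3,5-diol | COc1cc(CC[C@H](O)C[C@@H](O)CCc2cc(OC)c(O)c(OC)c2)ccc1O[Si](C(C)C)(C(C)C)C(C)C | intermediate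
15 | 4-[(3S,5S)-3,5-dihydroxy-7-{3-methoxy-4-[(triisopropylsilyl)oxy]phenyl}heptylidene]-2,6-dimethoxycyclohexa-2,5-dien-1-one (formed in the flask) | COc1cc(CC[C@H](O)C[C@@H](O)CC=C2C=C(OC)C(=O)C(OC)=C2)ccc1O[Si](C(C)C)(C(C)C)C(C)C | intermediate
16 | (2S,4R,6S)-2-(2-{3-methoxy-4-[(triisopropylsilyl)oxy]phenyl}ethyl)-6-(4-hydroxy-3,5-dimethoxyphenyl)oxan-4-ol | COc1cc(CC[C@H]2C[C@@H](O)C[C@@H](c3cc(OC)c(O)c(OC)c3)O2)ccc1O[Si](C(C)C)(C(C)C)C(C)C | intermediate
17 | (2S,4R,6S)-2-[2-(4-hydroxy-3-methoxyphenyl)ethyl]-6-(4-hydroxy-3,5-dimethoxyphenyl)oxan-4-ol | COc1cc(CC[C@H]2C[C@@H](O)C[C@@H](c3cc(OC)c(O)c(OC)c3)O2)ccc1O | target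

Total step count: 11
Longest linear sequence: 8 steps (steps 1, 2, 3, 4, 8, 9, 10, 11, from vanillin)

Steps most likely to fail

Step 10. The quinone methide may tautomerise to the 4-alkenylphenol or oligomerise before the hydroxyl adds, and the product phenol may be oxidised a second time on the silver oxide. The fallback forms O1–C6 at the ketone oxidation level by reductive etherification; it sets out from 9 and 7 and comes back at 16. Aldehyde 9 is condensed with propane-1,3-dithiol (BF3·OEt2, CH2Cl2, 0 °C) to 2-[4-(benzyloxy)-3,5-dimethoxyphenyl]-1,3-dithiane F1. Deprotonation with n-BuLi (THF, −78 °C) gives 2-[4-(benzyloxy)-3,5-dimethoxyphenyl]-2-lithio-1,3-dithiane F2, used in 2.2 equiv because the first equivalent is spent on the hydroxyl of 7. Opening of the epoxide of 7 at its terminus (dithiane umpolung, Corey–Seebach reaction) should give (2R,4S)-1-{2-[4-(benzyloxy)-3,5-dimethoxyphenyl]-1,3-dithian-2-yl}-6-{3-methoxy-4-[(triisopropylsilyl)oxy]phenyl}hexane-2,4-diol F3. Alkylative hydrolysis (MeI, CaCO3, aqueous MeCN, 45 °C) would unveil (3R,5S)-1-[4-(benzyloxy)-3,5-dimethoxyphenyl]-3,5-dihydroxy-7-{3-methoxy-4-[(triisopropylsilyl)oxy]phenyl}heptan-1-one F4. Et3SiH with BF3·OEt2 (CH2Cl2/MeCN, −40 °C) is expected to cyclise this δ-hydroxy ketone reductively, hydride adding axially to the cyclic oxocarbenium ion, to give the 2,6-cis oxane (2S,4R,6S)-2-[4-(benzyloxy)-3,5-dimethoxyphenyl]-6-(2-{3-methoxy-4-[(triisopropylsilyl)oxy]phenyl}ethyl)oxan-4-ol F5. A brief hydrogenolysis (H2, Pd/C, EtOAc, rt), monitored so that the cyclic benzylic ether is not attacked, then removes the benzyl ether and gives 16.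

Step 4. Wurtz-type homocoupling during magnesium insertion into the electron-rich benzylic chloride and a second opening of the bis-epoxide by the same reagent may erode the mono-adduct. The fallback replaces the Grignard reagent by an aryl dithiane anion made directly from the aldehyde, so steps 2 and 3 are not needed; it sets out from 2 and 5 and comes back at 13. Aldehyde 2 and propane-1,3-dithiol (BF3·OEt2 cat., CH2Cl2, 0 °C) give 2-{3-methoxy-4-[(triisopropylsilyl)oxy]phenyl}-1,3-dithiane F6. n-BuLi (THF, −78 °C) converts it into 2-lithio-2-{3-methoxy-4-[(triisopropylsilyl)oxy]phenyl}-1,3-dithiane F7, which is added to an excess of 5 (−78 to −20 °C) and should deliver (2R)-1-(2-{3-methoxy-4-[(triisopropylsilyl)oxy]phenyl}-1,3-dithian-2-yl)-3-[(2R)-oxiran-2-yl]propan-2-ol F8. The remaining epoxide is opened with Grignard reagent 12 exactly as in step 8 to give (2R,4S)-6-[4-(benzyloxy)-3,5-dimethoxyphenyl]-1-(2-{3-methoxy-4-[(triisopropylsilyl)oxy]phenyl}-1,3-dithian-2-yl)hexane-2,4-diol F9. Reductive desulfurisation with nickel boride (NiCl2·6H2O, NaBH4, MeOH/THF, 0 °C) then turns the dithiane carbon into the benzylic CH2 group and gives 13.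

Step 8. Opening of an epoxide that carries a magnesium alkoxide may be slow, chloride may open it to a chlorohydrin, and homocoupling of the benzylic halide costs more here because three equivalents are needed. The fallback uses a sulfone-stabilised benzylic carbanion in place of the Grignard reagent; it sets out from 11 and 7 and comes back at 13. Chloride 11 and PhSO2Na (DMF, rt) give 2-(benzyloxy)-1,3-dimethoxy-5-[(phenylsulfonyl)methyl]benzene F10. n-BuLi (THF, −78 °C) converts it into [4-(benzyloxy)-3,5-dimethoxyphenyl](phenylsulfonyl)methyllithium F11, used in 2.2 equiv. This should open the epoxide of 7 at its terminus (THF/DMPU, −78 to 0 °C) to give (3R,5S)-1-[4-(benzyloxy)-3,5-dimethoxyphenyl]-7-{3-methoxy-4-[(triisopropylsilyl)oxy]phenyl}-1-(phenylsulfonyl)heptane-3,5-diol F12 as a mixture of epimers at the sulfonyl carbon. Reductive desulfonylation with sodium amalgam (Na/Hg, Na2HPO4, MeOH/THF, −20 °C) removes that stereocentre and gives 13.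

Further compounds
F1 | step 10 | 2-[4-(benzyloxy)-3,5-dimethoxyphenyl]-1,3-dithiane | COc1cc(C2SCCCS2)cc(OC)c1OCc1ccccc1
F2 | step 10 | 2-[4-(benzyloxy)-3,5-dimethoxyphenyl]-2-lithio-1,3-dithiane | [Li]C1(c2cc(OC)c(OCc3ccccc3)c(OC)c2)SCCCS1
F3 | step 10 | (2R,4S)-1-{2-[4-(benzyloxy)-3,5-dimethoxyphenyl]-1,3-dithian-2-yl}-6-{3-methoxy-4-[(triisopropylsilyl)oxy]phenyl}hexane-2,4-diol | COc1cc(CC[C@H](O)C[C@@H](O)CC2(c3cc(OC)c(OCc4ccccc4)c(OC)c3)SCCCS2)ccc1O[Si](C(C)C)(C(C)C)C(C)C
F4 | step 10 | (3R,5S)-1-[4-(benzyloxy)-3,5-dimethoxyphenyl]-3,5-dihydroxy-7-{3-methoxy-4-[(triisopropylsilyl)oxy]phenyl}heptan-1-one | COc1cc(CC[C@H](O)C[C@@H](O)CC(=O)c2cc(OC)c(OCc3ccccc3)c(OC)c2)ccc1O[Si](C(C)C)(C(C)C)C(C)C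
F5 | step 10 | (2S,4R,6S)-2-[4-(benzyloxy)-3,5-dimethoxyphenyl]-6-(2-{3-methoxy-4-[(triisopropylsilyl)oxy]phenyl}ethyl)oxan-4-ol | COc1cc(CC[C@H]2C[C@@H](O)C[C@@H](c3cc(OC)c(OCc4ccccc4)c(OC)c3)O2)ccc1O[Si](C(C)C)(C(C)C)C(C)C
F6 | step 4 | 2-{3-methoxy-4-[(triisopropylsilyl)oxy]phenyl}-1,3-dithiane | COc1cc(C2SCCCS2)ccc1O[Si](C(C)C)(C(C)C)C(C)C
F7 | step 4 | 2-lithio-2-{3-methoxy-4-[(triisopropylsilyl)oxy]phenyl}-1,3-dithiane | [Li]C1(c2ccc(O[Si](C(C)C)(C(C)C)C(C)C)c(OC)c2)SCCCS1
F8 | step 4 | (2R)-1-(2-{3-methoxy-4-[(triisopropylsilyl)oxy]phenyl}-1,3-dithian-2-yl)-3-[(2R)-oxiran-2-yl]propan-2-ol | COc1cc(C2(C[C@H](O)C[C@@H]3CO3)SCCCS2)ccc1O[Si](C(C)C)(C(C)C)C(C)C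
F9 | step 4 | (2R,4S)-6-[4-(benzyloxy)-3,5-dimethoxyphenyl]-1-(2-{3-methoxy-4-[(triisopropylsilyl)oxy]phenyl}-1,3-dithian-2-yl)hexane-2,4-diol | COc1cc(C2(C[C@H](O)C[C@@H](O)CCc3cc(OC)c(OCc4ccccc4)c(OC)c3)SCCCS2)ccc1O[Si](C(C)C)(C(C)C)C(C)C
F10 | step 8 | 2-(benzyloxy)-1,3-dimethoxy-5-[(phenylsulfonyl)methyl]benzene | COc1cc(CS(=O)(=O)c2ccccc2)cc(OC)c1OCc1ccccc1
F11 | step 8 | [4-(benzyloxy)-3,5-dimethoxyphenyl](phenylsulfonyl)methyllithium | [Li]C(c1cc(OC)c(OCc2ccccc2)c(OC)c1)S(=O)(=O)c1ccccc1
F12 | step 8 | (3R,5S)-1-[4-(benzyloxy)-3,5-dimethoxyphenyl]-7-{3-methoxy-4-[(triisopropylsilyl)oxy]phenyl}-1-(phenylsulfonyl)heptane-3,5-diol (epimers at C1) | COc1cc(CC[C@H](O)C[C@@H](O)CC(c2cc(OC)c(OCc3ccccc3)c(OC)c2)S(=O)(=O)c2ccccc2)ccc1O[Si](C(C)C)(C(C)C)C(C)C
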